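The earlier runs and the new flask come from a simulation with constants of no real substance, noise included.

We count in percent of the starting material charged. A homo product counts as two, and the sum of target, open intermediate and homo product is what we can see of the opened material.

| setting | teal | blue | green | flask |
|---|---|---|---|---|
| starting material | 0.11 M | 0.11 M | 0.11 M | 0.11 M |
| fresh partner | 0.116 M (fed, over 25 h) | 0.116 M (fed, over 25 h) | 0.23 M (fed, over 25 h) | 0.116 M (fed, over 25 h) |
| coupling partner | 0.066 M | 0.26 M | 0.132 M | 0.132 M |
| remark | run made earlier; the fed solution adds 0.20 times the starting volume | run made earlier; the fed solution adds 0.20 times the starting volume | run made earlier; the fed solution adds 0.20 times the starting volume | the fed solution adds 0.20 times the starting volume |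
| time |  |  |  | 25 h |

| run | time / h | target / % | open intermediate / % | homo product / % |
|---|---|---|---|---|
| teal | 1.00 | 0.3 | 8.3 | 0.2 |
| teal | 3.00 | 0.1 | 18.3 | 1.2 |
| teal | 6.00 | 0.2 | 26.6 | 4.0 |
| teal | 8.00 | 0.6 | 28.1 | 6.9 |
| teal | 12.0 | 1.0 | 28.6 | 13.0 |
| teal | 15.0 | 1.6 | 26.5 | 17.0 |
| teal | 20.0 | 2.5 | 23.8 | 22.2 |
| blue | 1.00 | 0 | 28.0 | 1.1 |
| blue | 3.00 | 0.6 | 51.5 | 7.6 |
| blue | 6.00 | 2.7 | 54.3 | 25.0 |
| blue | 8.00 | 3.4 | 48.0 | 34.7 |
| blue | 12.0 | 7.5 | 37.8 | 48.5 |
| blue | 15.0 | 10.7 | 30.1 | 54.4 |
| blue | 20.0 | 15.1 | 20.5 | 60.2 |
| green | 1.50 | 0.7 | 21.5 | 0.5 |
| green | 3.00 | 0.9 | 33.1 | 2.8 |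
| green | 6.00 | 1.9 | 40.8 | 11.5 |
| green | 10.0 | 5.0 | 37.9 | 23.5 |
| green | 20.0 | 9.3 | 24.9 | 40.7 |

(readings scatter by 0.3 percentage points)

- a species is counted by the starting material in it: one homo product counts as two
- charges are per starting volume, the dose included; the dosed solution carries all of it

* amount of target in the flask at 25 h, in percent of the starting material charged
* amount of open intermediate in the flask at 25 h, in percent of the starting material charged
* amount of homo product in the flask at 25 h, in percent of the starting material charged

In the first hour the blue run opens 29.1% and the teal run 8.80%. Their logarithmic losses stand 3.73 to one, and their coupling charges 3.94 to one. So we take opening as starting material meeting coupling partner, one of each, and read from blue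

k = 1.41 M⁻¹ h⁻¹

For the flask, with the mean volume taken over the dose, we reckon

R = 0.132 M / 0.11 M = 1.20, N = k · 0.11 M · 25 h / mean volume = 3.52

u = (R − 1) / (R · exp((R − 1)N) − 1) = 14.0%

Here u is the unopened fraction, the part of the charge still starting material at the asked time if nothing else draws on coupling partner.

Was one number enough? Reckoned for 20.0 h with N = 2.87, the opened fraction stands above the readings by 2.1 percentage points in teal and 3 points in blue. In green, which has the flask's R but twice its fresh partner, the gap is wider, at 7.4 points. So one number was not enough: in all three runs the amount it reckons as opened stands above the sum of the readings, and these gaps test that sum, not how it splits. Taking blue's gap, we expect the three products to sum to 83.0%.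

The forecast gives 7.7% target, 24% open intermediate and 48% homo product, a sum of 79.7%, lower than ours. It leans on the green run: “The flask should sit close to green”.

The flask gives 7.06% target, 23.4% open intermediate and 50.6% homo product, each inside the forecast's range. Beside them it holds 2.84% over-reaction product, which our number does not carry and which is less than the forecast's 10 points width on homo product. Starting material left is 16.1%, against u of 14.0%.

    2 open intermediate → homo product (k = 0.900 M⁻¹ h⁻¹)
    fresh partner + target → over-reaction product (k = 0.530 M⁻¹ h⁻¹)
    coupling partner + fresh partner → second intermediate (k = 0.240 M⁻¹ h⁻¹)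
    open intermediate + second intermediate → target (k = 22.0 M⁻¹ h⁻¹)
    starting material + coupling partner → open intermediate (k = 1.40 M⁻¹ h⁻¹)

In the neighbour flask with 0.079 M coupling partner, R falls to 0.718, below one, so coupling partner is the limiting reagent, and u gives 38.4%, more than the flask's 14.0%. That flask leaves 40.5% starting material, with 3.06% target, 22.3% open intermediate and 32.6% homo product.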